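**Plan**
Retrosynthesis: after the allyl, silyl and ketal protecting groups are removed, ring A is cut at two neighbouring bonds at once, C6–O(aryl) and C1–CO2H. This leads back to a 3-methoxyaryne (C1≡C6) released from an ortho-silylaryl triflate, the ring B phenoxide and CO2.
Enabling feature: on ring A the ether-bearing C6 is bonded directly to the carboxyl-bearing C1, and C1 is bonded to the methoxy-bearing C2 (side chain on C3). An aryne across C1–C6 therefore takes the oxygen nucleophile at C6 and leaves the carbanion for CO2 at C1.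
Forward: ring A is made from 4-hydroxy-2-methoxybenzaldehyde (carbamate, methallylation, hydration, ketal, silylation between the two oxygens, triflation). Ring B is made from 2-methoxy-4-methylphenol (formylation, demethylation, allylation, reduction, silylation).
The two rings and CO2 are joined in step 12 and two deprotections finish the synthesis; no ring of the target is formed, only the temporary dioxane.
Stereochemistry: the single (R) carbinol centre is set by a chiral phosphoric acid-catalysed methallylboration (step 2) and carried through as the ketal.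

Key step: step 12

Assumption: the (R)-configured phosphoric acid is taken to send the methallyl group to the Re face of the aldehyde in step 2, as in allylborations of simple benzaldehydes, which corresponds to the (R) carbinol; were the sense opposite, the (S)-acid would be used.

Step 1
Reactants: 1 4-hydroxy-2-methoxybenzaldehyde
Product: 2 4-formyl-3-methoxyphenyl isopropylcarbamate
Conditions: i-PrNCO, Et3N (cat.), CH2Cl2, rt
Reagents that add atoms: isopropyl isocyanate, CC(C)N=C=O
Why: Amine-catalysed addition of the only hydroxyl group to the isocyanate (phenol carbamoylation) should give the secondary carbamate that later directs ring metalation and is removable under mild base.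

Step 2
Reactants: 2 4-formyl-3-methoxyphenyl isopropylcarbamate; 3 2-methylallylboronic acid pinacol ester
Product: 4 4-[(1R)-1-hydroxy-3-methylbut-3-en-1-yl]-3-methoxyphenyl isopropylcarbamate
Conditions: (R)-TRIP [(R)-3,3'-bis(2,4,6-triisopropylphenyl)-1,1'-binaphthyl-2,2'-diyl hydrogen phosphate] (5 mol%), 4 Å MS, toluene, −30 °C; aq. NaHCO3
Reagents that add atoms: none
Why: Chiral phosphoric acid-catalysed allylboration of an aldehyde, in which the acid binds the boronate oxygen and the formyl hydrogen in a chair transition state, should deliver the methallyl group to the Re face and so set the (R) carbinol centre.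

Step 3
Reactants: 4 4-[(1R)-1-hydroxy-3-methylbut-3-en-1-yl]-3-methoxyphenyl isopropylcarbamate
Product: 5 4-[(1R)-1,3-dihydroxy-3-methylbutyl]-3-methoxyphenyl isopropylcarbamate
Conditions: Co(acac)2 (20 mol%), PhSiH3, O2 (1 atm), THF, rt
Reagents that add atoms: dioxygen, O=O
Why: Mukaiyama hydration (hydrogen-atom transfer from a cobalt hydride to the 1,1-disubstituted alkene, capture of the tertiary radical by O2, silane reduction of the peroxide) should give the Markovnikov tertiary alcohol under neutral conditions that leave the carbinol centre and the carbamate alone.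

Step 4
Reactants: 5 4-[(1R)-1,3-dihydroxy-3-methylbutyl]-3-methoxyphenyl isopropylcarbamate
Product: 6 3-methoxy-4-[(4R)-2,2,6,6-tetramethyl-1,3-dioxan-4-yl]phenyl isopropylcarbamate
Conditions: 2-methoxypropene, pyridinium p-toluenesulfonate (cat.), CH2Cl2, 0 °C to rt; Et3N
Reagents that add atoms: 2-methoxypropene, COC(C)=C
Why: Acid-catalysed ketalisation of the 1,3-diol with an enol ether is irreversible under these mild conditions and should close the dioxane without ionising the benzylic C–O bond, masking both hydroxyl groups as one fluoride-stable unit.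

Step 5
Reactants: 6 3-methoxy-4-[(4R)-2,2,6,6-tetramethyl-1,3-dioxan-4-yl]phenyl isopropylcarbamate
Product: 10 3-methoxy-4-[(4R)-2,2,6,6-tetramethyl-1,3-dioxan-4-yl]-2-(trimethylsilyl)phenyl isopropylcarbamate, via N-silyl carbamate 7 (not isolated), via aryllithium 8 (not isolated), via bis-silyl carbamate 9 (not isolated)
Conditions: TMSOTf, TMEDA, Et2O, 0 °C to rt; n-BuLi, TMEDA, −78 °C; TMSCl, −78 °C to rt; aq. NaHCO3
Reagents that add atoms: chlorotrimethylsilane, C[Si](C)(C)Cl
Why: Directed ortho-metalation: once the N–H is masked in situ, butyllithium should remove the ring hydrogen flanked by the carbamate and methoxy oxygens (cooperating 1,3-directing groups), silylation of the aryllithium places silicon on C1, and the N–Si bond is hydrolysed on work-up.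

Step 6
Reactants: 10 3-methoxy-4-[(4R)-2,2,6,6-tetramethyl-1,3-dioxan-4-yl]-2-(trimethylsilyl)phenyl isopropylcarbamate
Product: 12 3-methoxy-4-[(4R)-2,2,6,6-tetramethyl-1,3-dioxan-4-yl]-2-(trimethylsilyl)phenyl trifluoromethanesulfonate, via silylphenol 11 (not isolated)
Conditions: DBU, Et2NH, MeCN, 40 °C; then PhNTf2, rt
Reagents that add atoms: N-phenylbis(trifluoromethanesulfonimide), O=S(=O)(N(c1ccccc1)S(=O)(=O)C(F)(F)F)C(F)(F)F
Why: Base-induced elimination of the secondary carbamate (the isocyanate is scavenged by diethylamine) frees the hindered phenoxide, which is triflated in the same flask by the mild triflyl donor, the standard one-pot route to ortho-silylaryl triflates.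

Step 7
Reactants: 13 2-methoxy-4-methylphenol
Product: 14 2-hydroxy-3-methoxy-5-methylbenzaldehyde
Conditions: MgCl2, Et3N, (CH2O)n, MeCN, reflux; aq. HCl
Reagents that add atoms: paraformaldehyde (formaldehyde), C=O
Why: Magnesium-mediated ortho-formylation (Casnati–Skattebøl reaction) should place the formyl group on the only free position ortho to the phenol, a second formaldehyde acting as hydride acceptor.

Step 8
Reactants: 14 2-hydroxy-3-methoxy-5-methylbenzaldehyde
Product: 15 2,3-dihydroxy-5-methylbenzaldehyde
Conditions: BBr3, CH2Cl2, −78 to 0 °C; H2O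
Reagents that add atoms: none
Why: Lewis acid cleavage of the aryl methyl ether by BBr3 frees the catechol so that a removable group can take the place of the methyl group.

Step 9
Reactants: 15 2,3-dihydroxy-5-methylbenzaldehyde
Product: 17 3-(allyloxy)-2-hydroxy-5-methylbenzaldehyde, via disodium catecholate 16 (not isolated)
Conditions: NaH (2.2 equiv), DMSO, rt; allyl bromide (1.0 equiv), rt; aq. HCl
Reagents that add atoms: allyl bromide, C=CCBr
Why: Williamson etherification of the dianion should be selective because the 3-oxide, which is neither conjugated with the formyl group nor chelated by it, is the more nucleophilic oxygen.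

Step 10
Reactants: 17 3-(allyloxy)-2-hydroxy-5-methylbenzaldehyde
Product: 18 2-(allyloxy)-6-(hydroxymethyl)-4-methylphenol
Conditions: NaBH4, MeOH/THF, 0 °C
Reagents that add atoms: none
Why: Borohydride reduction of the aldehyde gives the benzylic alcohol and leaves the allyl ether and the phenol untouched.

Step 11
Reactants: 18 2-(allyloxy)-6-(hydroxymethyl)-4-methylphenol
Product: 19 2-(allyloxy)-6-{[(tert-butyldimethylsilyl)oxy]methyl}-4-methylphenol
Conditions: TBSCl (1.05 equiv), imidazole, CH2Cl2, 0 °C
Reagents that add atoms: tert-butyldimethylsilyl chloride, CC(C)(C)[Si](C)(C)Cl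
Why: Imidazole-promoted silylation should take the primary alcohol in preference to the phenol, which is flanked on both sides, leaving the phenolic oxygen free as the nucleophile of the key step.

Step 12
Reactants: 12 3-methoxy-4-[(4R)-2,2,6,6-tetramethyl-1,3-dioxan-4-yl]-2-(trimethylsilyl)phenyl trifluoromethanesulfonate; 19 2-(allyloxy)-6-{[(tert-butyldimethylsilyl)oxy]methyl}-4-methylphenol; 20 carbon dioxide
Product: 23 6-[2-(allyloxy)-6-{[(tert-butyldimethylsilyl)oxy]methyl}-4-methylphenoxy]-2-methoxy-3-[(4R)-2,2,6,6-tetramethyl-1,3-dioxan-4-yl]benzoic acid, via potassium phenoxide 21 (not isolated), via aryne 22 (not isolated)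
Conditions: 19 (1.5 equiv), KH, THF, 0 °C; then KF, 18-crown-6, CO2 (1 atm), slow addition of 12, THF, 0 °C to rt; cold aq. KHSO4 (pH 4)
Reagents that add atoms: none
Why: Proposed new method: fluoride removes the silyl group from C1 and loss of triflate from C6 unveils aryne 22; phenoxide 21 adds to C6 to make the C6–O bond, and the aryl anion left on C1 adds to CO2 to make the C1–CO2 bond. The closest known reaction types are the three-component union of arynes with amines and CO2 to anthranilic acids and the addition of salicylate phenoxides to arynes with capture of the aryl anion by the ester carbonyl; the new element is pairing an anionic oxygen nucleophile with free CO2. No ring is closed and no stereocentre is formed; the (4R) centre of the dioxane is a spectator. The step needs regioselectivity, which the C2 methoxy group should secure by polarising the triple bond so that C6 (meta to it) is the electrophilic end and the C1 carbanion is inductively stabilised. It also needs capture by CO2 rather than by a proton, which the absence of proton donors should secure (phenoxide preformed with KH, every hydroxyl masked, THF in place of acetonitrile, CO2 atmosphere). Slow addition of 12 keeps the aryne concentration low so that the phenoxide, not the product carboxylate, meets it.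

Step 13
Reactants: 23 6-[2-(allyloxy)-6-{[(tert-butyldimethylsilyl)oxy]methyl}-4-methylphenoxy]-2-methoxy-3-[(4R)-2,2,6,6-tetramethyl-1,3-dioxan-4-yl]benzoic acid
Product: 24 6-[2-{[(tert-butyldimethylsilyl)oxy]methyl}-6-hydroxy-4-methylphenoxy]-2-methoxy-3-[(4R)-2,2,6,6-tetramethyl-1,3-dioxan-4-yl]benzoic acid
Conditions: Pd(PPh3)4 (5 mol%), morpholine, THF, rt; pH 4 buffer
Reagents that add atoms: none
Why: Tsuji–Trost deallylation, in which zerovalent palladium ionises the aryl allyl ether to a π-allyl complex that morpholine intercepts, should free the phenol without touching either benzylic C–O bond, the silyl ether or the ketal.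

Step 14
Reactants: 24 6-[2-{[(tert-butyldimethylsilyl)oxy]methyl}-6-hydroxy-4-methylphenoxy]-2-methoxy-3-[(4R)-2,2,6,6-tetramethyl-1,3-dioxan-4-yl]benzoic acid
Product: 25 6-[2-hydroxy-6-(hydroxymethyl)-4-methylphenoxy]-3-[(1R)-1,3-dihydroxy-3-methylbutyl]-2-methoxybenzoic acid (CNP0452050.1)
Conditions: AcOH/THF/H2O (3:1:1), rt
Reagents that add atoms: none
Why: Mild aqueous acid hydrolysis should remove the primary silyl ether and the strained ketal together while staying below the acidity at which the electron-rich benzylic carbinol ionises, so the (R) centre is kept.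

**Compound list**
1 | 4-hydroxy-2-methoxybenzaldehyde | COc1cc(O)ccc1C=O | starting material
2 | 4-formyl-3-methoxyphenyl isopropylcarbamate | COc1cc(OC(=O)NC(C)C)ccc1C=O | intermediate
3 | 2-methylallylboronic acid pinacol ester | CC(=C)CB1OC(C)(C)C(C)(C)O1 | starting material
4 | 4-[(1R)-1-hydroxy-3-methylbut-3-en-1-yl]-3-methoxyphenyl isopropylcarbamate | COc1cc(OC(=O)NC(C)C)ccc1[C@H](O)CC(C)=C | intermediate
5 | 4-[(1R)-1,3-dihydroxy-3-methylbutyl]-3-methoxyphenyl isopropylcarbamate | COc1cc(OC(=O)NC(C)C)ccc1[C@H](O)CC(C)(C)O | intermediate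
6 | 3-methoxy-4-[(4R)-2,2,6,6-tetramethyl-1,3-dioxan-4-yl]phenyl isopropylcarbamate | COc1cc(OC(=O)NC(C)C)ccc1[C@H]2CC(C)(C)OC(C)(C)O2 | intermediate
7 | N-trimethylsilyl derivative of 6 (N-silyl carbamate) | COc1cc(OC(=O)N(C(C)C)[Si](C)(C)C)ccc1[C@H]2CC(C)(C)OC(C)(C)O2 | intermediate
8 | 2-lithio derivative of 7 (aryllithium, lithium between the carbamate and methoxy groups) | COc1c([Li])c(OC(=O)N(C(C)C)[Si](C)(C)C)ccc1[C@H]2CC(C)(C)OC(C)(C)O2 | intermediate
9 | N,2-bis(trimethylsilyl) carbamate (bis-silyl carbamate) | COc1c([Si](C)(C)C)c(OC(=O)N(C(C)C)[Si](C)(C)C)ccc1[C@H]2CC(C)(C)OC(C)(C)O2 | intermediate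
10 | 3-methoxy-4-[(4R)-2,2,6,6-tetramethyl-1,3-dioxan-4-yl]-2-(trimethylsilyl)phenyl isopropylcarbamate | COc1c([Si](C)(C)C)c(OC(=O)NC(C)C)ccc1[C@H]2CC(C)(C)OC(C)(C)O2 | intermediate
11 | 3-methoxy-4-[(4R)-2,2,6,6-tetramethyl-1,3-dioxan-4-yl]-2-(trimethylsilyl)phenol (silylphenol) | COc1c([Si](C)(C)C)c(O)ccc1[C@H]2CC(C)(C)OC(C)(C)O2 | intermediate
12 | 3-methoxy-4-[(4R)-2,2,6,6-tetramethyl-1,3-dioxan-4-yl]-2-(trimethylsilyl)phenyl trifluoromethanesulfonate | COc1c([C@H]2CC(C)(C)OC(C)(C)O2)ccc(OS(=O)(=O)C(F)(F)F)c1[Si](C)(C)C | intermediate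
13 | 2-methoxy-4-methylphenol | COc1cc(C)ccc1O | starting material
14 | 2-hydroxy-3-methoxy-5-methylbenzaldehyde | COc1cc(C)cc(C=O)c1O | intermediate
15 | 2,3-dihydroxy-5-methylbenzaldehyde | Cc1cc(O)c(O)c(C=O)c1 | intermediate
16 | disodium 3-formyl-5-methylbenzene-1,2-diolate (disodium catecholate) | Cc1cc([O-])c([O-])c(C=O)c1.[Na+].[Na+] | intermediate
17 | 3-(allyloxy)-2-hydroxy-5-methylbenzaldehyde | C=CCOc1cc(C)cc(C=O)c1O | intermediate
18 | 2-(allyloxy)-6-(hydroxymethyl)-4-methylphenol | C=CCOc1cc(C)cc(CO)c1O | intermediate
19 | 2-(allyloxy)-6-{[(tert-butyldimethylsilyl)oxy]methyl}-4-methylphenol | C=CCOc1cc(C)cc(CO[Si](C)(C)C(C)(C)C)c1O | intermediate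
20 | carbon dioxide | O=C=O | starting material
21 | potassium 2-(allyloxy)-6-{[(tert-butyldimethylsilyl)oxy]methyl}-4-methylphenolate (potassium phenoxide) | C=CCOc1cc(C)cc(CO[Si](C)(C)C(C)(C)C)c1[O-].[K+] | intermediate
22 | 3-methoxy-4-[(4R)-2,2,6,6-tetramethyl-1,3-dioxan-4-yl]benzyne (aryne across C1–C6 of ring A) | COC1=C([C@H]2CC(C)(C)OC(C)(C)O2)C=CC#C1 | intermediate
23 | 6-[2-(allyloxy)-6-{[(tert-butyldimethylsilyl)oxy]methyl}-4-methylphenoxy]-2-methoxy-3-[(4R)-2,2,6,6-tetramethyl-1,3-dioxan-4-yl]benzoic acid | COc1c([C@H]2CC(C)(C)OC(C)(C)O2)ccc(Oc2c(OCC=C)cc(C)cc2CO[Si](C)(C)C(C)(C)C)c1C(=O)O | intermediate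
24 | 6-[2-{[(tert-butyldimethylsilyl)oxy]methyl}-6-hydroxy-4-methylphenoxy]-2-methoxy-3-[(4R)-2,2,6,6-tetramethyl-1,3-dioxan-4-yl]benzoic acid | COc1c([C@H]2CC(C)(C)OC(C)(C)O2)ccc(Oc2c(O)cc(C)cc2CO[Si](C)(C)C(C)(C)C)c1C(=O)O | intermediate
25 | 6-[2-hydroxy-6-(hydroxymethyl)-4-methylphenoxy]-3-[(1R)-1,3-dihydroxy-3-methylbutyl]-2-methoxybenzoic acid | COc1c([C@H](O)CC(C)(C)O)ccc(Oc2c(O)cc(C)cc2CO)c1C(=O)O | target

**Step count and risks**
Total: 14 steps. Longest linear sequence: 9 steps (steps 1–6 and 12–14, from 1); the ring B branch contributes 5 steps before the union.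

Steps most likely to fail:

Step 12 (new method). The C1 aryl anion may be protonated faster than it is carboxylated, by the crown ether, the solvent or an allylic or benzylic C–H of ring B. CO2 may also tie up the phenoxide as its carbonate half-ester and slow the addition. Either way only the C1–H ether, or no coupling, would result. The fallback uses known chemistry, sets out from 12 and 19 and returns at 23. The two would be joined in the established two-component manner (CsF, MeCN, rt), in which the phenol adds across aryne 22 with the same regiochemistry and the C1 anion is protonated. This gives (4R)-4-{4-[2-(allyloxy)-6-{[(tert-butyldimethylsilyl)oxy]methyl}-4-methylphenoxy]-2-methoxyphenyl}-2,2,6,6-tetramethyl-1,3-dioxane F1. Directed ortho-metalation of this ether at C1, the ring position between the methoxy and aryloxy oxygens (n-BuLi, TMEDA, THF, −78 °C, where this doubly flanked position should be metalated faster than the allylic and benzylic ones), followed by a CO2 quench would then give 23.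

Step 5. The silyl triflate used to mask the N–H may open the strained benzylic ketal, or incomplete masking may let butyllithium eliminate the secondary carbamate, so that clean ring metalation between the two oxygens is not reached. The fallback sets out from 6 and returns at 11; it changes the directing group to one that needs no Lewis acid and is cleaved by hydride. The secondary carbamate of 6 would be removed (DBU, Et2NH, MeCN, 40 °C) to give 3-methoxy-4-[(4R)-2,2,6,6-tetramethyl-1,3-dioxan-4-yl]phenol F2. Carbamoylation (ClC(O)NEt2, K2CO3, MeCN, reflux) would give 3-methoxy-4-[(4R)-2,2,6,6-tetramethyl-1,3-dioxan-4-yl]phenyl diethylcarbamate F3. This tertiary carbamate would be metalated directly (s-BuLi, TMEDA, THF, −78 °C) and silylated (TMSCl) to 3-methoxy-4-[(4R)-2,2,6,6-tetramethyl-1,3-dioxan-4-yl]-2-(trimethylsilyl)phenyl diethylcarbamate F4. Reductive cleavage with Cp2Zr(H)Cl (THF, rt) would give silylphenol 11, which is triflated as in step 6 to 12.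

Step 2. Facial discrimination may be insufficient in the allylboration of the ortho-methoxy aldehyde, through uncatalysed background addition or binding of the carbamate to the acid, which would erode the enantiomeric purity of the only stereocentre. The fallback sets out from 2 and returns at 4; it sets the centre by ketone reduction instead of C–C bond formation. Barbier methallylation of 2 (Zn, 3-bromo-2-methylpropene, THF/aq. NH4Cl) would give racemic 4-(1-hydroxy-3-methylbut-3-en-1-yl)-3-methoxyphenyl isopropylcarbamate F5. Dess–Martin oxidation (NaHCO3, CH2Cl2) would give 3-methoxy-4-(3-methylbut-3-enoyl)phenyl isopropylcarbamate F6. Corey–Bakshi–Shibata reduction with (S)-1-methyl-3,3-diphenyltetrahydro-1H,3H-pyrrolo[1,2-c][1,3,2]oxazaborole and catecholborane (toluene, −78 °C), the aryl group acting as the large substituent, should then give 4 without hydroborating the alkene.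

**Further compounds**
F1 | step 12 | (4R)-4-{4-[2-(allyloxy)-6-{[(tert-butyldimethylsilyl)oxy]methyl}-4-methylphenoxy]-2-methoxyphenyl}-2,2,6,6-tetramethyl-1,3-dioxane | COc1cc(Oc2c(OCC=C)cc(C)cc2CO[Si](C)(C)C(C)(C)C)ccc1[C@H]3CC(C)(C)OC(C)(C)O3
F2 | step 5 | 3-methoxy-4-[(4R)-2,2,6,6-tetramethyl-1,3-dioxan-4-yl]phenol | COc1cc(O)ccc1[C@H]2CC(C)(C)OC(C)(C)O2
F3 | step 5 | 3-methoxy-4-[(4R)-2,2,6,6-tetramethyl-1,3-dioxan-4-yl]phenyl diethylcarbamate | COc1cc(OC(=O)N(CC)CC)ccc1[C@H]2CC(C)(C)OC(C)(C)O2
F4 | step 5 | 3-methoxy-4-[(4R)-2,2,6,6-tetramethyl-1,3-dioxan-4-yl]-2-(trimethylsilyl)phenyl diethylcarbamate | COc1c([Si](C)(C)C)c(OC(=O)N(CC)CC)ccc1[C@H]2CC(C)(C)OC(C)(C)O2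
F5 | step 2 | racemic 4-(1-hydroxy-3-methylbut-3-en-1-yl)-3-methoxyphenyl isopropylcarbamate | COc1cc(OC(=O)NC(C)C)ccc1C(O)CC(C)=C
F6 | step 2 | 3-methoxy-4-(3-methylbut-3-enoyl)phenyl isopropylcarbamate | COc1cc(OC(=O)NC(C)C)ccc1C(=O)CC(C)=C
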